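Slowness here can be counted: how many electrophile half-lives fit into the run? One flask is charged with electrophile and solid nucleophile, and the solid dissolves as the run proceeds.

electrophile 0.17 M; solid nucleophile 0.306 M; time 4.0 min

- part of the electrophile that has reacted at 4.0 min
- share of free nucleophile in free nucleophile and protonated nucleophile together, at 4.0 min

We build the flask up by hand. With only the main step, and dissolved nucleophile held at its solubility 0.069 M, the electrophile decays pseudo-first-order with half-life 0.364 min. The half-life count, the run time divided by that half-life, is then 11.0, leaving 0.0488 %.

Now add the acid. Each acid set free protonates one nucleophile, so each electrophile costs two, and as long as no acid leaves the charge falls short by 0.0340 M: on that count the solid nucleophile is the limiting reagent.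

Add the dissolving. No nucleophile is in solution at the start. At the charged [electrophile], reaction and protonation together remove dissolved nucleophile with a constant of 0.156 s⁻¹, close to the dissolving coefficient 0.17 s⁻¹, so we estimate that [nucleophile] climbs to near 0.0359 M, half the solubility.

Last, add the escape of acid. Free acid stands at [protonated nucleophile]/(K2[nucleophile]). At an assumed ratio of 2 of protonated to free nucleophile, we estimate that the run returns 0.0587 M of nucleophile, more than the shortfall. We therefore keep [nucleophile] near 0.0359 M. The count drops to 5.72 and we commit to 98.1 % reacted, without a hand figure for the share.

The forecast, holding that “Each electrophile consumed takes two nucleophiles, one reacted and one protonated”, gives 98.8 % reacted, a little above ours, and a free share of 33 %.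

The simulation gives 98.7 % and 32.8 %, so the forecast stands. With the other amounts and the time held, the reacted part has moved by 5 points at a solid nucleophile charge of 0.243 M.

    electrophile + nucleophile → acid set free + target (k1 = 0.46 L mol⁻¹ s⁻¹)
    nucleophile + acid set free ⇌ protonated nucleophile, settled at all times (K2 = 9000 L mol⁻¹)
    solid nucleophile ⇌ nucleophile, rate k3*(cs3 - [nucleophile]) while solid is left; crystals form when [nucleophile] > cs3 (cs3 = 0.069 M, k3 = 0.17 s⁻¹)
    acid set free → by-product carried off (k4 = 1.1 s⁻¹)

In the flask, reaction and dissolving ran together while solid lasted: at 0.400 min, 52.7 % of the solid remained and target stood at 30.9 %. By 2.00 min the solid stood at 0 % and [nucleophile] at 0.0318 M; acid then kept leaving, with by-product going from 0.0316 M to 0.0747 M at 4.00 min, and [nucleophile] reached 0.0453 M. The 1.3 % of electrophile left in this flask at 4.00 min is a count of 6.28, fewer than 11.0. The neighbour charged with 1.2 M of solid nucleophile still holds 70.2 % of its solid at 4.00 min, and its 0.13 % of electrophile left is a count of 9.59.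

The constants used here were set for the occasion; what happens was integrated by code.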